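The depside is cut at its aryl ester into a ring B phenol and a ring A acid. Ring A carries its carboxyl carbon on C1, oxygen on C2 and C4 and the 2-oxoheptyl chain on C6, which is exactly the pattern obtained when a linear C14 chain with oxygen on every second carbon closes between C2 and C7. The key step therefore treats an open-chain methyl 3,5,7-triketo ester, whose fourth carbonyl (C9) is locked as a dioxolane, with dilute aqueous base: one C2–C7 aldol bond, dehydration and enolisation deliver the complete resorcylate ring A with the masked side chain already in place. The target has no stereocentres.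

Key step: step 4

Remarks on the chemistry:
- Chain locants C1–C14 refer to the open-chain ester, with C1 the ester carbon.
- The acid chloride of ring A is made without HCl, because the dioxolane must survive until after the depside bond is formed.
- Ring B is coupled as its 2,4-dihydroxy benzyl ester at the non-chelated hydroxyl and is methylated afterwards, which avoids a separate protection sequence.
- The carboxylation of olivetol is assumed to go at the ring carbon between a hydroxyl and the pentyl chain (para to the second hydroxyl).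

Step 1
Reactants: 1 4-hydroxy-6-methylpyran-2-one
Product: 2 methyl 3,5-dioxohexanoate
Conditions: Mg(OMe)2 (2 equiv), MeOH, reflux; then cold 1 M HCl
Reagents that add atoms: magnesium methoxide Mg(OMe)2, C[O-].C[O-].[Mg+2] (methoxy group; solvent methanol, CO, is the equivalent source)
Why: Methoxide opens the lactone carbonyl (ring-opening methanolysis of the pyranone), and the magnesium chelate of the resulting 3,5-diketo ester is shielded from retro-Claisen cleavage and re-closure until the acidic work-up.

Step 2
Reactants: 3 ethyl 3-oxooctanoate; 4 ethylene glycol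
Product: 5 ethyl 2-(2-pentyl-1,3-dioxolan-2-yl)acetate
Conditions: p-TsOH·H2O (cat.), toluene, reflux, Dean–Stark trap
Reagents that add atoms: ethylene glycol (4), OCCO
Why: Acid-catalysed ketalisation of the ketone of a β-keto ester, driven by azeotropic removal of water, with the ester carbonyl unreactive under these conditions.

Step 3
Reactants: 2 methyl 3,5-dioxohexanoate; 5 ethyl 2-(2-pentyl-1,3-dioxolan-2-yl)acetate
Product: 7 methyl 3,5,7-trioxo-8-(2-pentyl-1,3-dioxolan-2-yl)octanoate, via trilithium trianion 6 (not isolated)
Conditions: 2 (2 equiv), LiN(iPr)2 (6.0 equiv, commercial solution), THF, −78 → 0 °C; then 5 (1 equiv), 0 °C → rt; AcOH, −20 °C; crude 7 used at once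
Reagents that add atoms: none
Why: Claisen-type acylation of a 1,3,5-tricarbonyl trianion, in which the terminal C6 carbanion is the most basic and most nucleophilic site and attacks the ester carbonyl of 5, while the second equivalent of trianion takes up the proton of the more acidic product.

Step 4
Reactants: 7 methyl 3,5,7-trioxo-8-(2-pentyl-1,3-dioxolan-2-yl)octanoate
Product: 9 methyl 2,4-dihydroxy-6-[(2-pentyl-1,3-dioxolan-2-yl)methyl]benzoate, via aldol adduct 8 (not isolated)
Conditions: 0.5 M aq. KOH (4 equiv), N2, 0 °C → rt; then AcOH to pH 6 at 0 °C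
Reagents that add atoms: none
Why: Hydroxide converts 7 into its polyenolate, in which the C2 carbon (between the ester and the C3 carbonyl) adds to the C7 ketone, the only carbonyl not locked in an enolised 1,3-dicarbonyl unit, to give carbinol 8; loss of water across C6–C7 and enolisation of the C3 and C5 carbonyls then deliver the benzenoid ring. The closest known reaction type is the base-induced intramolecular aldol condensation of 3,5,7-triketo esters to orsellinate-type resorcylates. Ring A closes in a 6-(enolendo)-exo-trig mode with formation of the single C2–C7 bond. No stereocentre has to be controlled, since the two carbinol-stage centres of 8 vanish on aromatisation. The step needs the C2-to-C7 aldol to outrun C6-to-C1 Claisen closure, pyranone formation and any fold through C9: water as solvent and the absence of a chelating magnesium counter-ion leave the ester the poorest electrophile, the dioxolane takes C9 out of play, and C8, activated by one carbonyl only, is far less acidic than C2, C4 and C6. Dilute base at or below room temperature keeps ester saponification and β-elimination of the ketal oxygen slower than ring closure.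

Step 5
Reactants: 9 methyl 2,4-dihydroxy-6-[(2-pentyl-1,3-dioxolan-2-yl)methyl]benzoate
Product: 10 methyl 2,4-dimethoxy-6-[(2-pentyl-1,3-dioxolan-2-yl)methyl]benzoate
Conditions: MeI (6 equiv), K2CO3, acetone, reflux
Reagents that add atoms: iodomethane, CI
Why: Williamson O-methylation of both phenoxides, with reflux needed for the hydroxyl that is hydrogen-bonded to the ester, while the dioxolane and the ester are inert to anhydrous carbonate.

Step 6
Reactants: 10 methyl 2,4-dimethoxy-6-[(2-pentyl-1,3-dioxolan-2-yl)methyl]benzoate
Product: 11 2,4-dimethoxy-6-[(2-pentyl-1,3-dioxolan-2-yl)methyl]benzoic acid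
Conditions: KOH, DMSO/H2O (4:1), 90 °C; then cold aq. KHSO4 to pH 4, extraction at 0 °C; used directly
Reagents that add atoms: potassium hydroxide KOH, [K+].[OH-]
Why: BAc2 saponification of a di-ortho-substituted benzoate, which needs poorly solvated hydroxide in aqueous DMSO at raised temperature; ketal and aryl methyl ethers are base-stable and the acidification is kept cold and brief.

Step 7
Reactants: 12 olivetol (5-pentylbenzene-1,3-diol)
Product: 13 2,4-dihydroxy-6-pentylbenzoic acid (olivetolic acid)
Conditions: MeOMgOCO2Me (methylmagnesium carbonate, 2 M in DMF, 4 equiv), 120 °C, N2 sweep; then cold 1 M HCl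
Reagents that add atoms: methylmagnesium carbonate MeOMgOCO2Me, COC(=O)[O-].C[O-].[Mg+2]
Why: Chelation-directed ortho-carboxylation of a magnesium phenoxide (a Kolbe–Schmitt-type reaction with the Stiles reagent), expected at the ring carbon ortho to one hydroxyl and para to the other, with cold work-up to prevent decarboxylation.

Step 8
Reactants: 13 2,4-dihydroxy-6-pentylbenzoic acid
Product: 14 benzyl 2,4-dihydroxy-6-pentylbenzoate
Conditions: BnBr (1.05 equiv), KHCO3, DMF, rt
Reagents that add atoms: benzyl bromide, BrCc1ccccc1
Why: SN2 O-alkylation of the carboxylate, since hydrogencarbonate deprotonates the carboxylic acid but leaves both phenols essentially un-ionised and therefore unalkylated.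

Step 9
Reactants: 11 2,4-dimethoxy-6-[(2-pentyl-1,3-dioxolan-2-yl)methyl]benzoic acid; 14 benzyl 2,4-dihydroxy-6-pentylbenzoate
Product: 16 benzyl 4-({2,4-dimethoxy-6-[(2-pentyl-1,3-dioxolan-2-yl)methyl]benzoyl}oxy)-2-hydroxy-6-pentylbenzoate, via acid chloride 15 (not isolated)
Conditions: 11, 1-chloro-N,N,2-trimethylprop-1-en-1-amine (1.05 equiv), CH2Cl2, 0 °C → rt; then 14 (1.1 equiv), Et3N, DMAP (cat.), CH2Cl2, 0 °C → rt
Reagents that add atoms: none
Why: Acid chloride formation with the Ghosez reagent releases no HCl and so spares the dioxolane, and the DMAP-catalysed O-acylation then takes place at the more acidic, non-chelated para hydroxyl of 14, the ortho hydroxyl being held in a hydrogen bond to the benzyl ester and the masked ketone being unable to close an isocoumarin.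

Step 10
Reactants: 16 benzyl 4-({2,4-dimethoxy-6-[(2-pentyl-1,3-dioxolan-2-yl)methyl]benzoyl}oxy)-2-hydroxy-6-pentylbenzoate
Product: 17 benzyl 4-({2,4-dimethoxy-6-[(2-pentyl-1,3-dioxolan-2-yl)methyl]benzoyl}oxy)-2-methoxy-6-pentylbenzoate
Conditions: MeI (5 equiv), Cs2CO3 (1.5 equiv), dry DMF, rt
Reagents that add atoms: iodomethane, CI
Why: Williamson O-methylation of the remaining chelated phenol, under anhydrous carbonate conditions that are not nucleophilic enough to cleave the di-ortho-substituted aryl benzoate or the benzyl ester.

Step 11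
Reactants: 17 benzyl 4-({2,4-dimethoxy-6-[(2-pentyl-1,3-dioxolan-2-yl)methyl]benzoyl}oxy)-2-methoxy-6-pentylbenzoate
Product: 18 benzyl 4-{[2,4-dimethoxy-6-(2-oxoheptyl)benzoyl]oxy}-2-methoxy-6-pentylbenzoate
Conditions: p-TsOH·H2O (0.2 equiv), acetone/H2O (10:1), rt → 40 °C
Reagents that add atoms: water, O
Why: Acid-catalysed ketal hydrolysis through the oxocarbenium ion, under dilute acid at low temperature so that the aryl and benzyl esters survive and the freed ketone does not enol-lactonise onto the depside carbonyl.

Step 12
Reactants: 18 benzyl 4-{[2,4-dimethoxy-6-(2-oxoheptyl)benzoyl]oxy}-2-methoxy-6-pentylbenzoate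
Product: 19 4-{[2,4-dimethoxy-6-(2-oxoheptyl)benzoyl]oxy}-2-methoxy-6-pentylbenzoic acid (target)
Conditions: H2 (1 atm), 10% Pd/C, EtOAc, rt
Reagents that add atoms: none
Why: Catalytic hydrogenolysis of the benzylic C–O bond of the ester under neutral conditions, which should leave the aliphatic ketone, the aryl ester and the aryl ethers untouched.

Compound list
1 | 4-hydroxy-6-methylpyran-2-one | CC1=CC(O)=CC(=O)O1 | starting material
2 | methyl 3,5-dioxohexanoate | CC(=O)CC(=O)CC(=O)OC | intermediate
3 | ethyl 3-oxooctanoate | CCCCCC(=O)CC(=O)OCC | starting material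
4 | ethylene glycol | OCCO | starting material
5 | ethyl 2-(2-pentyl-1,3-dioxolan-2-yl)acetate | CCCCCC1(CC(=O)OCC)OCCO1 | intermediate
6 | trilithium trianion of methyl 3,5-dioxohexanoate | [Li+].[Li+].[Li+].C=C([O-])C=C([O-])C=C([O-])OC | intermediate (not isolated)
7 | methyl 3,5,7-trioxo-8-(2-pentyl-1,3-dioxolan-2-yl)octanoate | CCCCCC1(CC(=O)CC(=O)CC(=O)CC(=O)OC)OCCO1 | intermediate
8 | methyl 2-hydroxy-4,6-dioxo-2-[(2-pentyl-1,3-dioxolan-2-yl)methyl]cyclohexane-1-carboxylate (aldol adduct, stereoisomer mixture) | COC(=O)C1C(=O)CC(=O)CC1(O)CC1(CCCCC)OCCO1 | intermediate (not isolated)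
9 | methyl 2,4-dihydroxy-6-[(2-pentyl-1,3-dioxolan-2-yl)methyl]benzoate | CCCCCC1(Cc2cc(O)cc(O)c2C(=O)OC)OCCO1 | intermediate
10 | methyl 2,4-dimethoxy-6-[(2-pentyl-1,3-dioxolan-2-yl)methyl]benzoate | CCCCCC1(Cc2cc(OC)cc(OC)c2C(=O)OC)OCCO1 | intermediate
11 | 2,4-dimethoxy-6-[(2-pentyl-1,3-dioxolan-2-yl)methyl]benzoic acid | CCCCCC1(Cc2cc(OC)cc(OC)c2C(=O)O)OCCO1 | intermediate
12 | olivetol (5-pentylbenzene-1,3-diol) | CCCCCc1cc(O)cc(O)c1 | starting material
13 | 2,4-dihydroxy-6-pentylbenzoic acid | CCCCCc1cc(O)cc(O)c1C(=O)O | intermediate
14 | benzyl 2,4-dihydroxy-6-pentylbenzoate | CCCCCc1cc(O)cc(O)c1C(=O)OCc1ccccc1 | intermediate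
15 | 2,4-dimethoxy-6-[(2-pentyl-1,3-dioxolan-2-yl)methyl]benzoyl chloride | CCCCCC1(Cc2cc(OC)cc(OC)c2C(=O)Cl)OCCO1 | intermediate (not isolated)
16 | benzyl 4-({2,4-dimethoxy-6-[(2-pentyl-1,3-dioxolan-2-yl)methyl]benzoyl}oxy)-2-hydroxy-6-pentylbenzoate | CCCCCC1(Cc2cc(OC)cc(OC)c2C(=O)Oc2cc(CCCCC)c(C(=O)OCc3ccccc3)c(O)c2)OCCO1 | intermediate
17 | benzyl 4-({2,4-dimethoxy-6-[(2-pentyl-1,3-dioxolan-2-yl)methyl]benzoyl}oxy)-2-methoxy-6-pentylbenzoate | CCCCCC1(Cc2cc(OC)cc(OC)c2C(=O)Oc2cc(CCCCC)c(C(=O)OCc3ccccc3)c(OC)c2)OCCO1 | intermediate
18 | benzyl 4-{[2,4-dimethoxy-6-(2-oxoheptyl)benzoyl]oxy}-2-methoxy-6-pentylbenzoate | CCCCCC(=O)Cc1cc(OC)cc(OC)c1C(=O)Oc1cc(CCCCC)c(C(=O)OCc2ccccc2)c(OC)c1 | intermediate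
19 | 4-{[2,4-dimethoxy-6-(2-oxoheptyl)benzoyl]oxy}-2-methoxy-6-pentylbenzoic acid | CCCCCC(=O)Cc1cc(OC)cc(OC)c1C(=O)Oc1cc(CCCCC)c(C(=O)O)c(OC)c1 | target

Total step count: 12.
Longest linear sequence: 9 steps (steps 1, 3, 4, 5, 6, 9, 10, 11, 12, from compound 1).

Steps most likely to fail

1. Step 4 (ring closure). The chain may fold through the wrong enolate and carbonyl pair (Claisen closure onto the ester or lactonisation to a hydroxypyranone). The ester may also be saponified, or the dioxolane opened by β-elimination, before the ring has formed. The fallback builds ring A by Michael–Claisen annulation and oxidative aromatisation; it sets out from compound 5 and comes back at compound 9. Ester 5 would be reduced with iBu2AlH (toluene, −78 °C) to 2-(2-pentyl-1,3-dioxolan-2-yl)acetaldehyde F1. A Wittig reaction with 1-(triphenylphosphoranylidene)propan-2-one (CH2Cl2, rt) should then give (E)-5-(2-pentyl-1,3-dioxolan-2-yl)pent-3-en-2-one F2. Conjugate addition of dimethyl malonate (NaOMe, MeOH, reflux) with Claisen closure in the same flask should furnish methyl 2,4-dioxo-6-[(2-pentyl-1,3-dioxolan-2-yl)methyl]cyclohexane-1-carboxylate F3, the dihydro form of ring A. Bromination and dehydrobromination (Br2, NaOAc, DMF, 0 → 60 °C) would aromatise it to 9.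

2. Step 3 (trianion acylation). Proton transfer from the α-methylene of 5 to the strongly basic trianion, followed by opening of the dioxolane, may compete with C-acylation, and the reaction may stall as the product quenches unreacted trianion. The fallback changes the acyl donor; it sets out from compound 5 and comes back at compound 7. Ester 5 would be converted with MeNHOMe·HCl and iPrMgCl (THF, −20 °C) into N-methoxy-N-methyl-2-(2-pentyl-1,3-dioxolan-2-yl)acetamide F4. Its less acidic α-protons and the chelated tetrahedral adduct, which persists until the quench, should allow trianion 6 to be acylated once and to release 7 only on work-up.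

3. Step 9 (depside coupling). Site selectivity between the two hydroxyls of 14 may be incomplete (acylation at the chelated hydroxyl or double acylation), and the hindered aroyl chloride may react too slowly with the hydrogen-bonded diol. The fallback differentiates the hydroxyls before coupling; it sets out from compound 14 and comes back at compound 17, so that compound 16 and step 10 are bypassed. Compound 14 would be protected at the non-chelated hydroxyl (MOMCl, iPr2NEt, CH2Cl2, 0 °C) to give benzyl 2-hydroxy-4-(methoxymethoxy)-6-pentylbenzoate F5. Methylation (MeI, K2CO3, DMF) should give benzyl 2-methoxy-4-(methoxymethoxy)-6-pentylbenzoate F6, and acetal cleavage (2 M aq. HCl, THF, 40 °C) benzyl 4-hydroxy-2-methoxy-6-pentylbenzoate F7. This single unchelated phenol would then be acylated with acid chloride 15 (Et3N, DMAP, CH2Cl2) to give 17.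

Further compounds
F1 | step 4 | 2-(2-pentyl-1,3-dioxolan-2-yl)acetaldehyde | CCCCCC1(CC=O)OCCO1
F2 | step 4 | (E)-5-(2-pentyl-1,3-dioxolan-2-yl)pent-3-en-2-one | CCCCCC1(C/C=C/C(C)=O)OCCO1
F3 | step 4 | methyl 2,4-dioxo-6-[(2-pentyl-1,3-dioxolan-2-yl)methyl]cyclohexane-1-carboxylate (racemic, stereoisomer mixture) | CCCCCC1(CC2CC(=O)CC(=O)C2C(=O)OC)OCCO1
F4 | step 3 | N-methoxy-N-methyl-2-(2-pentyl-1,3-dioxolan-2-yl)acetamide | CCCCCC1(CC(=O)N(C)OC)OCCO1
F5 | step 9 | benzyl 2-hydroxy-4-(methoxymethoxy)-6-pentylbenzoate | CCCCCc1cc(OCOC)cc(O)c1C(=O)OCc1ccccc1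
F6 | step 9 | benzyl 2-methoxy-4-(methoxymethoxy)-6-pentylbenzoate | CCCCCc1cc(OCOC)cc(OC)c1C(=O)OCc1ccccc1
F7 | step 9 | benzyl 4-hydroxy-2-methoxy-6-pentylbenzoate | CCCCCc1cc(O)cc(OC)c1C(=O)OCc1ccccc1
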